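**Strategy.** Everything rests on disconnecting the C2–C3 bond of the dihydrobenzofuran: C2 is the benzylic ether carbon that carries ring C and C3 is bonded directly to ring B, so a ring-B aryl(ester) carbene can insert into a C–H bond of the ring-C benzyloxy CH2 group placed ortho to it. One dirhodium-catalysed operation forms C2–C3, closes the oxygen ring and fixes C2 and, after base equilibration, trans C3. The precursor is a methyl aryldiazoacetate; its parent arylacetic acid also becomes ring A, where an auxiliary anti-aldol adds ring D and the (1S,2S)-diol. The two halves are united through an auxiliary-derived (R)-butyrolactone and its trans-selective α-benzylation.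

Key step: step 9

Labels: ring A = phenol ring on the lactone α-CH2; ring B = benzo ring of the dihydrobenzofuran; ring C = guaiacyl ring on C2; ring D = guaiacyl ring on the carbinol carbon; BMP = 4-(benzyloxy)-3-methoxyphenyl; TBS = tert-butyldimethylsilyl. Target configuration: dihydrobenzofuran 2S,3R (trans), lactone 3R,4R (trans), diol 1S,2S (anti).

Assumption: Rh2(R-PTTL)4 (dirhodium tetrakis[N-phthaloyl-(R)-tert-leucinate]) is taken to deliver the 2S series; should the sense of induction be the opposite, the mirror-image catalyst Rh2(S-PTTL)4 is used and nothing else changes.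

**Route**

Step 1
Reactants: 1 vanillin; 2 allyl bromide
Product: 3 4-(allyloxy)-3-methoxybenzaldehyde
Conditions: K2CO3, acetone, reflux
Reagents that add atoms: none
Why: Williamson ether synthesis, in which the phenoxide displaces bromide from the allylic halide by SN2.

Step 2
Reactants: 3 4-(allyloxy)-3-methoxybenzaldehyde
Product: 4 5-allylvanillin (3-allyl-4-hydroxy-5-methoxybenzaldehyde)
Conditions: neat, 200 °C
Reagents that add atoms: none
Why: aromatic Claisen rearrangement, whose concerted [3,3] shift delivers the allyl group to the only free ortho position before tautomerisation restores the phenol.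

Step 3
Reactants: 4 5-allylvanillin; 5 [4-(benzyloxy)-3-methoxyphenyl]methanol
Product: 6 3-allyl-4-(BMP-methoxy)-5-methoxybenzaldehyde
Conditions: PPh3, DIAD, THF, 0 °C to rt
Reagents that add atoms: none
Why: Mitsunobu etherification, in which the acidic para-formyl phenol is alkylated by the activated primary benzylic alcohol, so that no labile electron-rich benzylic halide has to be made.

Step 4
Reactants: 6 3-allyl-4-(BMP-methoxy)-5-methoxybenzaldehyde
Product: 7 [3-allyl-4-(BMP-methoxy)-5-methoxyphenyl]methanol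
Conditions: NaBH4, MeOH/THF, 0 °C
Reagents that add atoms: none
Why: borohydride reduction of an aryl aldehyde, to which the alkene and the ethers are inert.

Step 5
Reactants: 7 [3-allyl-4-(BMP-methoxy)-5-methoxyphenyl]methanol
Product: 8 TBS ether of 7
Conditions: TBSCl, imidazole, DMF, rt
Reagents that add atoms: tert-butyldimethylsilyl chloride, CC(C)(C)[Si](C)(C)Cl
Why: silylation of a primary alcohol, which masks the C5 arm through the oxidation, diazo and carbene steps.

Step 6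
Reactants: 8 TBS ether of 7
Product: 10 2-[2-(BMP-methoxy)-5-(TBS-oxymethyl)-3-methoxyphenyl]acetic acid, via arylacetaldehyde 9 (not isolated)
Conditions: OsO4 (cat.), NaIO4, 2,6-lutidine, dioxane/H2O, rt; extractive work-up; then NaClO2, NaH2PO4, 2-methyl-2-butene, t-BuOH/H2O, 0 °C to rt
Reagents that add atoms: sodium periodate, [Na+].[O-]I(=O)(=O)=O; sodium chlorite, [Na+].[O-]Cl=O
Why: Lemieux–Johnson cleavage of the terminal alkene followed at once by Pinnick oxidation, so that the enolisable arylacetaldehyde is never stored and the chlorine scavenger protects the electron-rich rings.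

Step 7
Reactants: 10 arylacetic acid
Product: 11 methyl 2-[2-(BMP-methoxy)-5-(TBS-oxymethyl)-3-methoxyphenyl]acetate
Conditions: MeI, K2CO3, DMF, rt
Reagents that add atoms: iodomethane, CI
Why: carboxylate O-alkylation (SN2 esterification) under conditions that leave silyl and benzyl ethers untouched.

Step 8
Reactants: 11 methyl arylacetate
Product: 12 methyl 2-diazo-2-[2-(BMP-methoxy)-5-(TBS-oxymethyl)-3-methoxyphenyl]acetate
Conditions: 4-acetamidobenzenesulfonyl azide, DBU, MeCN, 0 °C to rt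
Reagents that add atoms: 4-acetamidobenzenesulfonyl azide, CC(=O)Nc1ccc(cc1)S(=O)(=O)N=[N+]=[N-]
Why: Regitz diazo transfer, in which DBU deprotonates the benzylic α-position of the arylacetate and the sulfonyl azide hands over N2.

Step 9
Reactants: 12 methyl aryldiazoacetate
Product: 14 methyl (2S,3S)-trans-2-(BMP)-5-(TBS-oxymethyl)-7-methoxy-2,3-dihydro-1-benzofuran-3-carboxylate, via cis-(2S,3R) ester 13 (not isolated)
Conditions: Rh2(R-PTTL)4 (1 mol %), toluene, −60 °C, slow addition of 12; then NaOMe, MeOH, rt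
Reagents that add atoms: none
Why: The dirhodium tetracarboxylate expels N2 from the aryldiazoacetate to give an electrophilic donor/acceptor carbene on the ring-B benzylic carbon, which inserts into a C–H bond of the ortho O–CH2–ring C group through a concerted, asynchronous three-centre transition state with hydride-transfer character. The closest known reaction type is the chiral dirhodium carboxylate-catalysed intramolecular C–H insertion of ortho-benzyloxy aryldiazoacetates to 2-aryl-2,3-dihydrobenzofuran-3-carboxylates. The oxygen ring closes by 1,5-insertion, that is five-membered ring formation through the new C2–C3 bond. C2 is set by the chiral pocket of the phthaloyl-tert-leucinate ligands, which selects one of the two enantiotopic benzylic hydrogens, whereas C3 arises cis under kinetic control and is then epimerised by methoxide through the ester enolate to the more stable trans (2S,3S) ester with C2 untouched. The step needs site selectivity over the O–CH2 groups of the benzyl and silyl ethers and over the methoxy groups, and chemoselectivity over carbene dimerisation and aromatic addition; the substrate secures the former because only the ortho benzyloxy CH2 can reach the carbene through a five-membered transition state and it is doubly activated by the ether oxygen and the electron-rich ring C, while low temperature and slow addition suppress bimolecular paths.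

Step 10
Reactants: 14 trans ester
Product: 15 [(2S,3R)-2-(BMP)-5-(TBS-oxymethyl)-7-methoxy-2,3-dihydro-1-benzofuran-3-yl]methanol
Conditions: LiBH4, THF, 0 °C to rt
Reagents that add atoms: none
Why: borohydride reduction of the ester to the primary alcohol, which removes the epimerisable position at C3 and spares silyl and benzyl ethers.

Step 11
Reactants: 15 dihydrobenzofuran carbinol
Product: 16 (2S,3R)-3-(benzyloxymethyl)-2-(BMP)-5-(TBS-oxymethyl)-7-methoxy-2,3-dihydro-1-benzofuran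
Conditions: NaH, BnBr, Bu4NI (cat.), THF/DMF, 0 °C to rt
Reagents that add atoms: benzyl bromide, BrCc1ccccc1
Why: Williamson benzylation of the primary alkoxide, giving an ether that survives all later base and acid steps and leaves in the final hydrogenolysis.

Step 12
Reactants: 16 benzyl ether
Product: 17 [(2S,3R)-3-(benzyloxymethyl)-2-(BMP)-7-methoxy-2,3-dihydro-1-benzofuran-5-yl]methanol
Conditions: Bu4NF, THF, 0 °C
Reagents that add atoms: none
Why: fluoride-mediated desilylation, selective for the Si–O bond in the presence of benzyl ethers.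

Step 13
Reactants: 17 C5 benzylic alcohol
Product: 18 (2S,3R)-3-(benzyloxymethyl)-2-(BMP)-5-(bromomethyl)-7-methoxy-2,3-dihydro-1-benzofuran
Conditions: CBr4, PPh3, CH2Cl2, 0 °C; used directly
Reagents that add atoms: carbon tetrabromide, BrC(Br)(Br)Br
Why: Appel bromination of a primary benzylic alcohol under neutral conditions.

Step 14
Reactants: 19 4-tert-butoxy-4-oxobutanoic acid; 20 (R)-4-benzyl-1,3-oxazolidin-2-one
Product: 22 tert-butyl 4-[(4R)-4-benzyl-2-oxo-1,3-oxazolidin-3-yl]-4-oxobutanoate, via mixed pivalic anhydride 21 (not isolated)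
Conditions: PivCl, Et3N, THF, −20 °C; then 20, LiCl, rt
Reagents that add atoms: none
Why: N-acylation of the oxazolidinone through a mixed pivalic anhydride, which is attacked at the less hindered carbonyl.

Step 15
Reactants: 22 succinyl imide; 18 benzylic bromide
Product: 23 tert-butyl (3R)-4-[(4R)-4-benzyl-2-oxo-1,3-oxazolidin-3-yl]-3-{[(2S,3R)-3-(benzyloxymethyl)-2-(BMP)-7-methoxy-2,3-dihydro-1-benzofuran-5-yl]methyl}-4-oxobutanoate
Conditions: NaN(SiMe3)2, THF, −78 °C; then 18, −78 to −40 °C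
Reagents that add atoms: none
Why: Evans alkylation, in which the chelated Z-sodium enolate forms at the more acidic imide α-CH2 and is benzylated on the face away from the auxiliary benzyl group, setting the (R) centre.

Step 16
Reactants: 23 alkylated imide
Product: 25 (4R)-4-{[(2S,3R)-3-(benzyloxymethyl)-2-(BMP)-7-methoxy-2,3-dihydro-1-benzofuran-5-yl]methyl}oxolan-2-one, via hydroxy tert-butyl ester 24 (not isolated)
Conditions: LiBH4, H2O (1 equiv), THF, 0 °C; then TsOH·H2O (cat.), toluene, 60 °C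
Reagents that add atoms: none
Why: chemoselective reductive cleavage of the N-acyl oxazolidinone (the hindered tert-butyl ester is spared) followed by acid-catalysed lactonisation, neither of which touches the stereocentre.

Step 17
Reactants: 10 arylacetic acid; 26 (S)-4-benzyl-1,3-oxazolidin-2-one
Product: 28 (4S)-4-benzyl-3-{2-[2-(BMP-methoxy)-5-(TBS-oxymethyl)-3-methoxyphenyl]acetyl}-1,3-oxazolidin-2-one, via mixed pivalic anhydride 27 (not isolated)
Conditions: PivCl, Et3N, THF, −20 °C; then 26, LiCl, rt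
Reagents that add atoms: none
Why: N-acylation of the oxazolidinone through a mixed pivalic anhydride, as in step 14.

Step 18
Reactants: 28 arylacetyl imide; 29 4-(benzyloxy)-3-methoxybenzaldehyde
Product: 31 (4S)-4-benzyl-3-[(2R,3S)-3-(BMP)-2-[2-(BMP-methoxy)-5-(hydroxymethyl)-3-methoxyphenyl]-3-hydroxypropanoyl]-1,3-oxazolidin-2-one, via trimethylsilyl ether 30 (not isolated)
Conditions: MgCl2 (0.2 equiv), Et3N, Me3SiCl, EtOAc, rt; then HF·pyridine, pyridine/THF, 0 °C to rt
Reagents that add atoms: none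
Why: magnesium halide-catalysed direct anti-aldol of an N-acyl oxazolidinone with a non-enolisable aromatic aldehyde, in which the chelated Z-magnesium enolate adds on the face away from the auxiliary benzyl group through a boat-like transition state (setting 2R and 3S together), O-silylation turns the magnesium over, and HF·pyridine then removes both silyl groups.

Step 19
Reactants: 31 anti-aldol imide
Product: 32 (1S,2S)-1-(BMP)-2-[2-(BMP-methoxy)-5-(hydroxymethyl)-3-methoxyphenyl]propane-1,3-diol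
Conditions: LiBH4, MeOH (1 equiv), THF, 0 °C
Reagents that add atoms: none
Why: reductive removal of the oxazolidinone auxiliary, which turns the imide carbonyl into the primary alcohol and ends the epimerisability of the α-carbon.

Step 20
Reactants: 32 triol
Product: 33 {4-(BMP-methoxy)-3-[(4S,5S)-4-(BMP)-2,2-dimethyl-1,3-dioxan-5-yl]-5-methoxyphenyl}methanol
Conditions: 2,2-dimethoxypropane, PPTS (cat.), acetone, rt; aqueous NaHCO3 work-up
Reagents that add atoms: 2,2-dimethoxypropane, COC(C)(C)OC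
Why: acid-catalysed transacetalisation, which closes only the 1,3-diol to a six-membered acetonide with both aryl groups equatorial and leaves the remote benzylic alcohol free.

Step 21
Reactants: 33 acetonide alcohol
Product: 34 (4S,5S)-4-(BMP)-5-[2-(BMP-methoxy)-5-(bromomethyl)-3-methoxyphenyl]-2,2-dimethyl-1,3-dioxane
Conditions: CBr4, PPh3, CH2Cl2, 0 °C; used directly
Reagents that add atoms: carbon tetrabromide, BrC(Br)(Br)Br
Why: Appel bromination of the primary benzylic alcohol under neutral conditions that the acetonide tolerates.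

Step 22
Reactants: 25 (R)-lactone; 34 ring-A benzylic bromide
Product: 35 (3R,4R)-3-{[4-(BMP-methoxy)-3-[(4S,5S)-4-(BMP)-2,2-dimethyl-1,3-dioxan-5-yl]-5-methoxyphenyl]methyl}-4-{[(2S,3R)-3-(benzyloxymethyl)-2-(BMP)-7-methoxy-2,3-dihydro-1-benzofuran-5-yl]methyl}oxolan-2-one
Conditions: LiN(SiMe3)2, THF, −78 °C; then 34, DMPU, −78 to −30 °C
Reagents that add atoms: none
Why: lactone enolate alkylation, in which the lithium enolate attacks the benzylic bromide anti to the C4 substituent and so gives the trans (3R,4R) lactone.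

Step 23
Reactants: 35 protected lactone
Product: 36 (3R,4R)-3-{[4-(BMP-methoxy)-3-[(1S,2S)-1-(BMP)-1,3-dihydroxypropan-2-yl]-5-methoxyphenyl]methyl}-4-{[(2S,3R)-3-(benzyloxymethyl)-2-(BMP)-7-methoxy-2,3-dihydro-1-benzofuran-5-yl]methyl}oxolan-2-one
Conditions: AcOH/THF/H2O (3:1:1), 45 °C
Reagents that add atoms: none
Why: acid-catalysed acetal hydrolysis, done while every phenol is still masked so that the benzylic carbinol cannot ionise and be captured by the ortho-phenol of ring A.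

Step 24
Reactants: 36 diol
Product: 37 CNP0186558.2 (target)
Conditions: H2 (1 atm), 10% Pd/C, EtOAc/MeOH, rt
Reagents that add atoms: none
Why: neutral heterogeneous hydrogenolysis, which cleaves the four O-benzyl groups and the ring-A aryl benzylic ether, while the secondary benzylic alcohol, the cyclic C2–O ether and the lactone react more slowly and should persist.

**Compound list**

1 | vanillin | COc1cc(C=O)ccc1O | starting material
2 | allyl bromide | C=CCBr | starting material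
3 | 4-(allyloxy)-3-methoxybenzaldehyde | COc1cc(C=O)ccc1OCC=C | intermediate
4 | 3-allyl-4-hydroxy-5-methoxybenzaldehyde (5-allylvanillin) | COc1cc(C=O)cc(CC=C)c1O | intermediate
5 | [4-(benzyloxy)-3-methoxyphenyl]methanol | COc1cc(CO)ccc1OCc1ccccc1 | starting material
6 | 3-allyl-4-{[4-(benzyloxy)-3-methoxyphenyl]methoxy}-5-methoxybenzaldehyde | COc1cc(C=O)cc(CC=C)c1OCc1ccc(OCc2ccccc2)c(OC)c1 | intermediate
7 | (3-allyl-4-{[4-(benzyloxy)-3-methoxyphenyl]methoxy}-5-methoxyphenyl)methanol | COc1cc(CO)cc(CC=C)c1OCc1ccc(OCc2ccccc2)c(OC)c1 | intermediate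
8 | [(3-allyl-4-{[4-(benzyloxy)-3-methoxyphenyl]methoxy}-5-methoxyphenyl)methoxy](tert-butyl)dimethylsilane | COc1cc(CO[Si](C)(C)C(C)(C)C)cc(CC=C)c1OCc1ccc(OCc2ccccc2)c(OC)c1 | intermediate
9 | 2-(2-{[4-(benzyloxy)-3-methoxyphenyl]methoxy}-5-{[(tert-butyldimethylsilyl)oxy]methyl}-3-methoxyphenyl)acetaldehyde | COc1cc(CO[Si](C)(C)C(C)(C)C)cc(CC=O)c1OCc1ccc(OCc2ccccc2)c(OC)c1 | intermediate
10 | 2-(2-{[4-(benzyloxy)-3-methoxyphenyl]methoxy}-5-{[(tert-butyldimethylsilyl)oxy]methyl}-3-methoxyphenyl)acetic acid | COc1cc(CO[Si](C)(C)C(C)(C)C)cc(CC(=O)O)c1OCc1ccc(OCc2ccccc2)c(OC)c1 | intermediate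
11 | methyl 2-(2-{[4-(benzyloxy)-3-methoxyphenyl]methoxy}-5-{[(tert-butyldimethylsilyl)oxy]methyl}-3-methoxyphenyl)acetate | COC(=O)Cc1cc(CO[Si](C)(C)C(C)(C)C)cc(OC)c1OCc1ccc(OCc2ccccc2)c(OC)c1 | intermediate
12 | methyl 2-diazo-2-(2-{[4-(benzyloxy)-3-methoxyphenyl]methoxy}-5-{[(tert-butyldimethylsilyl)oxy]methyl}-3-methoxyphenyl)acetate | COC(=O)C(=[N+]=[N-])c1cc(CO[Si](C)(C)C(C)(C)C)cc(OC)c1OCc1ccc(OCc2ccccc2)c(OC)c1 | intermediate
13 | methyl (2S,3R)-2-[4-(benzyloxy)-3-methoxyphenyl]-5-{[(tert-butyldimethylsilyl)oxy]methyl}-7-methoxy-2,3-dihydro-1-benzofuran-3-carboxylate (cis) | CC(C)(C)[Si](C)(C)OCc1cc(OC)c2c(c1)[C@@H](C(=O)OC)[C@@H](c1ccc(OCc3ccccc3)c(OC)c1)O2 | intermediate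
14 | methyl (2S,3S)-2-[4-(benzyloxy)-3-methoxyphenyl]-5-{[(tert-butyldimethylsilyl)oxy]methyl}-7-methoxy-2,3-dihydro-1-benzofuran-3-carboxylate (trans) | CC(C)(C)[Si](C)(C)OCc1cc(OC)c2c(c1)[C@H](C(=O)OC)[C@@H](c1ccc(OCc3ccccc3)c(OC)c1)O2 | intermediate
15 | [(2S,3R)-2-[4-(benzyloxy)-3-methoxyphenyl]-5-{[(tert-butyldimethylsilyl)oxy]methyl}-7-methoxy-2,3-dihydro-1-benzofuran-3-yl]methanol | CC(C)(C)[Si](C)(C)OCc1cc(OC)c2c(c1)[C@H](CO)[C@@H](c1ccc(OCc3ccccc3)c(OC)c1)O2 | intermediate
16 | (2S,3R)-3-[(benzyloxy)methyl]-2-[4-(benzyloxy)-3-methoxyphenyl]-5-{[(tert-butyldimethylsilyl)oxy]methyl}-7-methoxy-2,3-dihydro-1-benzofuran | CC(C)(C)[Si](C)(C)OCc1cc(OC)c2c(c1)[C@H](COCc1ccccc1)[C@@H](c1ccc(OCc3ccccc3)c(OC)c1)O2 | intermediate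
17 | [(2S,3R)-3-[(benzyloxy)methyl]-2-[4-(benzyloxy)-3-methoxyphenyl]-7-methoxy-2,3-dihydro-1-benzofuran-5-yl]methanol | OCc1cc(OC)c2c(c1)[C@H](COCc1ccccc1)[C@@H](c1ccc(OCc3ccccc3)c(OC)c1)O2 | intermediate
18 | (2S,3R)-3-[(benzyloxy)methyl]-2-[4-(benzyloxy)-3-methoxyphenyl]-5-(bromomethyl)-7-methoxy-2,3-dihydro-1-benzofuran | BrCc1cc(OC)c2c(c1)[C@H](COCc1ccccc1)[C@@H](c1ccc(OCc3ccccc3)c(OC)c1)O2 | intermediate
19 | 4-tert-butoxy-4-oxobutanoic acid | CC(C)(C)OC(=O)CCC(=O)O | starting material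
20 | (R)-4-benzyl-1,3-oxazolidin-2-one | O=C1N[C@H](Cc2ccccc2)CO1 | starting material
21 | 4-tert-butoxy-4-oxobutanoic pivalic anhydride | CC(C)(C)OC(=O)CCC(=O)OC(=O)C(C)(C)C | intermediate
22 | tert-butyl 4-[(4R)-4-benzyl-2-oxo-1,3-oxazolidin-3-yl]-4-oxobutanoate | CC(C)(C)OC(=O)CCC(=O)N1[C@H](Cc2ccccc2)COC1=O | intermediate
23 | tert-butyl (3R)-4-[(4R)-4-benzyl-2-oxo-1,3-oxazolidin-3-yl]-3-{[(2S,3R)-3-[(benzyloxy)methyl]-2-[4-(benzyloxy)-3-methoxyphenyl]-7-methoxy-2,3-dihydro-1-benzofuran-5-yl]methyl}-4-oxobutanoate | CC(C)(C)OC(=O)C[C@@H](Cc1cc(OC)c2c(c1)[C@H](COCc1ccccc1)[C@@H](c1ccc(OCc3ccccc3)c(OC)c1)O2)C(=O)N1[C@H](Cc2ccccc2)COC1=O | intermediate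
24 | tert-butyl (3R)-3-{[(2S,3R)-3-[(benzyloxy)methyl]-2-[4-(benzyloxy)-3-methoxyphenyl]-7-methoxy-2,3-dihydro-1-benzofuran-5-yl]methyl}-4-hydroxybutanoate | CC(C)(C)OC(=O)C[C@@H](Cc1cc(OC)c2c(c1)[C@H](COCc1ccccc1)[C@@H](c1ccc(OCc3ccccc3)c(OC)c1)O2)CO | intermediate
25 | (4R)-4-{[(2S,3R)-3-[(benzyloxy)methyl]-2-[4-(benzyloxy)-3-methoxyphenyl]-7-methoxy-2,3-dihydro-1-benzofuran-5-yl]methyl}oxolan-2-one | O=C1C[C@@H](Cc2cc(OC)c3c(c2)[C@H](COCc2ccccc2)[C@@H](c2ccc(OCc4ccccc4)c(OC)c2)O3)CO1 | intermediate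
26 | (S)-4-benzyl-1,3-oxazolidin-2-one | O=C1N[C@@H](Cc2ccccc2)CO1 | starting material
27 | 2-(2-{[4-(benzyloxy)-3-methoxyphenyl]methoxy}-5-{[(tert-butyldimethylsilyl)oxy]methyl}-3-methoxyphenyl)acetic pivalic anhydride | COc1cc(CO[Si](C)(C)C(C)(C)C)cc(CC(=O)OC(=O)C(C)(C)C)c1OCc1ccc(OCc2ccccc2)c(OC)c1 | intermediate
28 | (4S)-4-benzyl-3-[2-(2-{[4-(benzyloxy)-3-methoxyphenyl]methoxy}-5-{[(tert-butyldimethylsilyl)oxy]methyl}-3-methoxyphenyl)acetyl]-1,3-oxazolidin-2-one | COc1cc(CO[Si](C)(C)C(C)(C)C)cc(CC(=O)N2[C@@H](Cc3ccccc3)COC2=O)c1OCc1ccc(OCc2ccccc2)c(OC)c1 | intermediate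
29 | 4-(benzyloxy)-3-methoxybenzaldehyde | COc1cc(C=O)ccc1OCc1ccccc1 | starting material
30 | (4S)-4-benzyl-3-[(2R,3S)-3-[4-(benzyloxy)-3-methoxyphenyl]-2-(2-{[4-(benzyloxy)-3-methoxyphenyl]methoxy}-5-{[(tert-butyldimethylsilyl)oxy]methyl}-3-methoxyphenyl)-3-[(trimethylsilyl)oxy]propanoyl]-1,3-oxazolidin-2-one | COc1cc([C@@H](O[Si](C)(C)C)[C@H](C(=O)N2[C@@H](Cc3ccccc3)COC2=O)c2cc(CO[Si](C)(C)C(C)(C)C)cc(OC)c2OCc2ccc(OCc3ccccc3)c(OC)c2)ccc1OCc1ccccc1 | intermediate
31 | (4S)-4-benzyl-3-[(2R,3S)-3-[4-(benzyloxy)-3-methoxyphenyl]-2-(2-{[4-(benzyloxy)-3-methoxyphenyl]methoxy}-5-(hydroxymethyl)-3-methoxyphenyl)-3-hydroxypropanoyl]-1,3-oxazolidin-2-one | COc1cc([C@@H](O)[C@H](C(=O)N2[C@@H](Cc3ccccc3)COC2=O)c2cc(CO)cc(OC)c2OCc2ccc(OCc3ccccc3)c(OC)c2)ccc1OCc1ccccc1 | intermediate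
32 | (1S,2S)-1-[4-(benzyloxy)-3-methoxyphenyl]-2-(2-{[4-(benzyloxy)-3-methoxyphenyl]methoxy}-5-(hydroxymethyl)-3-methoxyphenyl)propane-1,3-diol | COc1cc([C@@H](O)[C@H](CO)c2cc(CO)cc(OC)c2OCc2ccc(OCc3ccccc3)c(OC)c2)ccc1OCc1ccccc1 | intermediate
33 | (4-{[4-(benzyloxy)-3-methoxyphenyl]methoxy}-3-[(4S,5S)-4-[4-(benzyloxy)-3-methoxyphenyl]-2,2-dimethyl-1,3-dioxan-5-yl]-5-methoxyphenyl)methanol | COc1cc([C@H]2OC(C)(C)OC[C@@H]2c2cc(CO)cc(OC)c2OCc2ccc(OCc3ccccc3)c(OC)c2)ccc1OCc1ccccc1 | intermediate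
34 | (4S,5S)-4-[4-(benzyloxy)-3-methoxyphenyl]-5-(2-{[4-(benzyloxy)-3-methoxyphenyl]methoxy}-5-(bromomethyl)-3-methoxyphenyl)-2,2-dimethyl-1,3-dioxane | COc1cc([C@H]2OC(C)(C)OC[C@@H]2c2cc(CBr)cc(OC)c2OCc2ccc(OCc3ccccc3)c(OC)c2)ccc1OCc1ccccc1 | intermediate
35 | (3R,4R)-3-[(4-{[4-(benzyloxy)-3-methoxyphenyl]methoxy}-3-[(4S,5S)-4-[4-(benzyloxy)-3-methoxyphenyl]-2,2-dimethyl-1,3-dioxan-5-yl]-5-methoxyphenyl)methyl]-4-{[(2S,3R)-3-[(benzyloxy)methyl]-2-[4-(benzyloxy)-3-methoxyphenyl]-7-methoxy-2,3-dihydro-1-benzofuran-5-yl]methyl}oxolan-2-one | COc1cc([C@H]2OC(C)(C)OC[C@@H]2c2cc(C[C@H]3C(=O)OC[C@@H]3Cc3cc(OC)c4c(c3)[C@H](COCc3ccccc3)[C@@H](c3ccc(OCc5ccccc5)c(OC)c3)O4)cc(OC)c2OCc2ccc(OCc3ccccc3)c(OC)c2)ccc1OCc1ccccc1 | intermediate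
36 | (3R,4R)-3-[(4-{[4-(benzyloxy)-3-methoxyphenyl]methoxy}-3-[(1S,2S)-1-[4-(benzyloxy)-3-methoxyphenyl]-1,3-dihydroxypropan-2-yl]-5-methoxyphenyl)methyl]-4-{[(2S,3R)-3-[(benzyloxy)methyl]-2-[4-(benzyloxy)-3-methoxyphenyl]-7-methoxy-2,3-dihydro-1-benzofuran-5-yl]methyl}oxolan-2-one | COc1cc([C@@H](O)[C@H](CO)c2cc(C[C@H]3C(=O)OC[C@@H]3Cc3cc(OC)c4c(c3)[C@H](COCc3ccccc3)[C@@H](c3ccc(OCc5ccccc5)c(OC)c3)O4)cc(OC)c2OCc2ccc(OCc3ccccc3)c(OC)c2)ccc1OCc1ccccc1 | intermediate
37 | CNP0186558.2: (3R,4R)-3-({3-[(1S,2S)-1,3-dihydroxy-1-(4-hydroxy-3-methoxyphenyl)propan-2-yl]-4-hydroxy-5-methoxyphenyl}methyl)-4-{[(2S,3R)-2-(4-hydroxy-3-methoxyphenyl)-3-(hydroxymethyl)-7-methoxy-2,3-dihydro-1-benzofuran-5-yl]methyl}oxolan-2-one | COc1cc([C@@H](O)[C@H](CO)c2cc(C[C@H]3C(=O)OC[C@@H]3Cc3cc(OC)c4c(c3)[C@H](CO)[C@@H](c3ccc(O)c(OC)c3)O4)cc(OC)c2O)ccc1O | target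

**Step count and risk**

Total step count: 24. Longest linear sequence: 18 steps (steps 1–13, 15, 16, 22, 23, 24).

Steps most likely to fail:

Step 9. The carbene may discriminate poorly between the two enantiotopic benzylic hydrogens on this heavily oxygenated substrate, or be diverted into dimerisation or aromatic addition, so that the insertion product forms in low enantiomeric purity or low amount. The fallback abandons carbene chemistry and sets out from imide 28 and aldehyde 29. A dibutylboron-mediated Evans syn-aldol (Bu2BOTf, i-Pr2NEt, CH2Cl2, −78 to 0 °C) should give the syn-aldol adduct F1, whose α-carbon already has the configuration needed at C3. LiBH4 then removes the auxiliary to give the syn diol F2. Hydrogenolysis (H2, Pd/C, EtOAc) frees both phenols to give the bisphenol triol F3. Mild acid (PPTS, CH2Cl2) ionises the para-hydroxybenzylic alcohol to a quinone methide, which the ring-B phenol captures trans to the C3 substituent, giving the phenylcoumaran phenol F4. K2CO3 and BnBr in acetone re-benzylate the ring-C phenol, and the route is rejoined at alcohol 15.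

Step 18. The magnesium enolate of an arylacetyl imide may add with an insufficient anti/syn ratio or eroded facial control, or the α-aryl adduct may epimerise or undergo retro-aldol cleavage before it is silylated. The fallback again sets out from imide 28 and aldehyde 29 but replaces the catalytic soft-enolisation manifold by a stoichiometric, preformed dibutylboron Z-enolate (Bu2BOTf, i-Pr2NEt, CH2Cl2, −78 °C). This enolate is added to aldehyde 29 precomplexed with Et2AlCl. Boron stays chelated to the imide and the externally activated aldehyde is attacked through an open transition state, a known way to anti adducts of the same α-configuration. It should give the silyl-retaining anti adduct F5, and HF·pyridine then returns the route at diol imide 31.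

Step 22. The SN2 union of two large fragments may be slow relative to ionisation of the electron-rich bromide and to proton exchange between enolate and product, leading to recovered lactone or double alkylation. The fallback sets out from alcohol 33 and lactone 25 and forms the same bond by carbonyl addition. MnO2 oxidises 33 to the ring-A aldehyde F6. The lithium enolate of 25 adds to F6 at −78 °C anti to the C4 substituent to give the β-hydroxy lactone F7 as a mixture of carbinol epimers. O-Phenyl chlorothionoformate with pyridine and DMAP gives the thiocarbonate F8. Barton–McCombie deoxygenation (Bu3SnH, AIBN, toluene, 80 °C) removes the superfluous oxygen and returns the route at 35.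

Further compounds
F1 | step 9 | (4S)-4-benzyl-3-[(2S,3S)-3-[4-(benzyloxy)-3-methoxyphenyl]-2-(2-{[4-(benzyloxy)-3-methoxyphenyl]methoxy}-5-{[(tert-butyldimethylsilyl)oxy]methyl}-3-methoxyphenyl)-3-hydroxypropanoyl]-1,3-oxazolidin-2-one (syn-aldol adduct) | COc1cc([C@@H](O)[C@@H](C(=O)N2[C@@H](Cc3ccccc3)COC2=O)c2cc(CO[Si](C)(C)C(C)(C)C)cc(OC)c2OCc2ccc(OCc3ccccc3)c(OC)c2)ccc1OCc1ccccc1
F2 | step 9 | (1S,2R)-1-[4-(benzyloxy)-3-methoxyphenyl]-2-(2-{[4-(benzyloxy)-3-methoxyphenyl]methoxy}-5-{[(tert-butyldimethylsilyl)oxy]methyl}-3-methoxyphenyl)propane-1,3-diol (syn diol) | COc1cc([C@@H](O)[C@@H](CO)c2cc(CO[Si](C)(C)C(C)(C)C)cc(OC)c2OCc2ccc(OCc3ccccc3)c(OC)c2)ccc1OCc1ccccc1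
F3 | step 9 | (1S,2R)-2-(5-{[(tert-butyldimethylsilyl)oxy]methyl}-2-hydroxy-3-methoxyphenyl)-1-(4-hydroxy-3-methoxyphenyl)propane-1,3-diol (bisphenol triol) | COc1cc([C@@H](O)[C@@H](CO)c2cc(CO[Si](C)(C)C(C)(C)C)cc(OC)c2O)ccc1O
F4 | step 9 | 4-[(2S,3R)-5-{[(tert-butyldimethylsilyl)oxy]methyl}-3-(hydroxymethyl)-7-methoxy-2,3-dihydro-1-benzofuran-2-yl]-2-methoxyphenol (phenylcoumaran phenol) | CC(C)(C)[Si](C)(C)OCc1cc(OC)c2c(c1)[C@H](CO)[C@@H](c1ccc(O)c(OC)c1)O2
F5 | step 18 | (4S)-4-benzyl-3-[(2R,3S)-3-[4-(benzyloxy)-3-methoxyphenyl]-2-(2-{[4-(benzyloxy)-3-methoxyphenyl]methoxy}-5-{[(tert-butyldimethylsilyl)oxy]methyl}-3-methoxyphenyl)-3-hydroxypropanoyl]-1,3-oxazolidin-2-one (silyl-retaining anti adduct) | COc1cc([C@@H](O)[C@H](C(=O)N2[C@@H](Cc3ccccc3)COC2=O)c2cc(CO[Si](C)(C)C(C)(C)C)cc(OC)c2OCc2ccc(OCc3ccccc3)c(OC)c2)ccc1OCc1ccccc1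
F6 | step 22 | 4-{[4-(benzyloxy)-3-methoxyphenyl]methoxy}-3-[(4S,5S)-4-[4-(benzyloxy)-3-methoxyphenyl]-2,2-dimethyl-1,3-dioxan-5-yl]-5-methoxybenzaldehyde (ring-A aldehyde) | COc1cc([C@H]2OC(C)(C)OC[C@@H]2c2cc(C=O)cc(OC)c2OCc2ccc(OCc3ccccc3)c(OC)c2)ccc1OCc1ccccc1
F7 | step 22 | (3S,4R)-3-[(4-{[4-(benzyloxy)-3-methoxyphenyl]methoxy}-3-[(4S,5S)-4-[4-(benzyloxy)-3-methoxyphenyl]-2,2-dimethyl-1,3-dioxan-5-yl]-5-methoxyphenyl)(hydroxy)methyl]-4-{[(2S,3R)-3-[(benzyloxy)methyl]-2-[4-(benzyloxy)-3-methoxyphenyl]-7-methoxy-2,3-dihydro-1-benzofuran-5-yl]methyl}oxolan-2-one (β-hydroxy lactone, carbinol epimers) | COc1cc([C@H]2OC(C)(C)OC[C@@H]2c2cc(C(O)[C@H]3C(=O)OC[C@@H]3Cc3cc(OC)c4c(c3)[C@H](COCc3ccccc3)[C@@H](c3ccc(OCc5ccccc5)c(OC)c3)O4)cc(OC)c2OCc2ccc(OCc3ccccc3)c(OC)c2)ccc1OCc1ccccc1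
F8 | step 22 | O-phenyl thiocarbonate of F7 at the new carbinol (carbinol epimers) | COc1cc([C@H]2OC(C)(C)OC[C@@H]2c2cc(C(OC(=S)Oc3ccccc3)[C@H]3C(=O)OC[C@@H]3Cc3cc(OC)c4c(c3)[C@H](COCc3ccccc3)[C@@H](c3ccc(OCc5ccccc5)c(OC)c3)O4)cc(OC)c2OCc2ccc(OCc3ccccc3)c(OC)c2)ccc1OCc1ccccc1
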